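The route rests on disconnecting the ten-membered carbocycle (C1–C10, briarane numbering) at C2–C3 and closing it last, after the cyclohexane, the spiro-epoxide and the γ-lactone exist. The key step exploits the C2 allylic carbinol next to the (3Z,5E)-diene: an intramolecular Nozaki–Hiyama–Kishi addition of a (Z)-dienyl iodide (C3) to the neopentyl aldehyde on quaternary C1 should form the ring and the C2 stereocentre in one operation. The precursor is a seco-aldehyde in which the cis,cis-diene, the trans-substituted lactone (C7/C8) and the cyclohexane (C1/C10) already fold C3 towards C2.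

Key step: step 22

Remark: atoms carry briarane numbers (C1–C20; "α" = face opposite the C15 methyl); compounds 1, 2, 12, 16, 17 and all reagents are assumed to be commercial.

Step 1
Reactants: 1 (E)-3-(tert-butyldimethylsilyloxy)-N,N-dimethylbuta-1,3-dien-1-amine; 2 ethyl (E)-3-methyl-4-oxobut-2-enoate
Product: 4 ethyl (1S,2S)-2-formyl-2-methyl-5-oxocyclohex-3-ene-1-carboxylate (formyl trans to ester; sets C1 and C10), via cycloadduct 3 (not isolated)
Conditions: (salen)Cr(III)–SbF6 catalyst (5 mol%), 4 Å MS, CH2Cl2, −40 °C; then AcCl, CH2Cl2/Et2O, −78 °C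
Reagents that add atoms: none
Why: Catalytic asymmetric Diels–Alder reaction of a 1-amino-3-siloxydiene with an α-substituted enal, followed by acylative β-elimination of the amine: the catalyst-bound formyl group sends the nucleophilic diene terminus to C10 and selects one face of the dienophile, which sets quaternary C1, while the E geometry of 2 becomes the trans relation of C2 and C9.

Step 2
Reactants: 4 enone
Product: 5 ethyl 2-formyl-2-methyl-6-methylidene-5-oxocyclohex-3-ene-1-carboxylate (C11=C20 methylidene; other centres as in 4)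
Conditions: (CH2O)n, N-methylanilinium trifluoroacetate, THF, 65 °C; used crude
Reagents that add atoms: formaldehyde (as paraformaldehyde), C=O
Why: Mannich-type α-methylenation: C11 is the only enolisable α-carbon of the enone (C13 is vinylic, C1 quaternary), so C20 should enter regiospecifically and no stereocentre is formed.

Step 3
Reactants: 5 methylidene dienone
Product: 6 ethyl 5-formyl-5-methyl-8-oxo-1-oxaspiro[2.5]oct-6-ene-4-carboxylate (11,20-epoxide, oxygen α, trans to the ester)
Conditions: t-BuOOH, DBU, CH2Cl2, −20 → 0 °C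
Reagents that add atoms: tert-butyl hydroperoxide, CC(C)(C)OO
Why: Weitz–Scheffer (nucleophilic) epoxidation: the peroxide should add to the unhindered exocyclic C20 rather than to neopentyl C14, and the enolate should close the C11–O bond on the α-face, anti to the adjacent pseudo-axial C10 ester, which sets spiro-C11.

Step 4
Reactants: 6 spiro-epoxy enone aldehyde
Product: 7 ethyl 5-(hydroxymethyl)-5-methyl-8-oxo-1-oxaspiro[2.5]oct-6-ene-4-carboxylate (C2 alcohol)
Conditions: NaBH4 (0.3 equiv), EtOH/CH2Cl2 (3:7), −78 °C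
Reagents that add atoms: none
Why: Chemoselective low-temperature hydride reduction of the aldehyde in the presence of the conjugated ketone and the ester; no stereocentre is formed.

Step 5
Reactants: 7 hydroxy ester
Product: 8 5-(hydroxymethyl)-5-methyl-8-oxo-1-oxaspiro[2.5]oct-6-ene-4-carboxylic acid (C9 acid)
Conditions: LiOH·H2O, THF/H2O, 0 °C → rt; 1 M HCl to pH 4
Reagents that add atoms: lithium hydroxide, [Li+].[OH-]
Why: Saponification, placed before the base-mediated next step so that the C2 alkoxide cannot lactonise onto the C9 ester; C10 is epimerisable but the trans-diequatorial arrangement is the stable one.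

Step 6
Reactants: 8 hydroxy acid
Product: 9 anisylidene acetal acid (C2–O and 14α-O bridged as a 2-(4-methoxyphenyl)-1,3-dioxane, aryl equatorial; 12-ketone; 11,20-epoxide; C9 acid)
Conditions: 4-methoxybenzaldehyde (3 equiv), t-BuOK (1.2 equiv), THF, 0 °C; 1 M HCl to pH 4–5
Reagents that add atoms: 4-methoxybenzaldehyde, COc1ccc(C=O)cc1
Why: Hemiacetal formation and intramolecular oxa-Michael addition: the C2–O–CH(Ar)–O⁻ alkoxide adds 6-exo to C14 of the enone, so the C14–O bond can only form cis to C2 (α), and the reversible acetal carbon should settle with the aryl group equatorial.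

Step 7
Reactants: 9 acetal acid
Product: 11 diazomethyl ketone (C9 ketone, C8 = CHN2; rest as in 9), via mixed anhydride 10 (not isolated)
Conditions: i-BuOCOCl, N-methylmorpholine, THF, −15 °C; then TMSCHN2, MeCN, 0 °C → rt
Reagents that add atoms: (trimethylsilyl)diazomethane, C[Si](C)(C)C=[N+]=[N-]; isobutyl chloroformate, CC(C)COC(Cl)=O (in 10 only)
Why: Acylation of the diazoalkane by the mixed anhydride and protodesilylation on work-up (first stage of an Arndt–Eistert sequence) should give the diazoketone whose diazo carbon is C8; no stereocentre is touched and the hindered C12 ketone should not react with this mild diazoalkane.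

Step 8
Reactants: 12 but-2-yne-1,4-diol
Product: 13 4-(tert-butyldiphenylsilyloxy)but-2-yn-1-ol
Conditions: 12 (3 equiv), TBDPSCl, imidazole, DMF, 0 °C
Reagents that add atoms: tert-butyl(chloro)diphenylsilane, CC(C)(C)[Si](Cl)(c1ccccc1)c1ccccc1
Why: Statistical monosilylation of the symmetrical diol used in excess.

Step 9
Reactants: 13 monosilylated butynediol
Product: 15 (Z)-4-(tert-butyldiphenylsilyloxy)-3-iodobut-2-en-1-ol, via alkenylaluminate 14 (not isolated)
Conditions: Red-Al, THF, 0 °C → rt; then I2, −78 °C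
Reagents that add atoms: iodine, II; sodium bis(2-methoxyethoxy)aluminium dihydride, [Na+].COCCO[AlH2-]OCCOC (in 14 only)
Why: Hydroxyl-directed trans-hydroalumination places H on C6 and Al on C5 in a five-membered aluminate, and iodinolysis with retention gives the (Z)-iodoalkene in which C7 and iodine are cis, the geometry that becomes the 5E alkene.

Step 10
Reactants: 16 acetylene; 17 hexamethylditin
Product: 18 (Z)-1,2-bis(trimethylstannyl)ethene
Conditions: Pd(PPh3)4 (2 mol%), dioxane, 60 °C, sealed vessel
Reagents that add atoms: none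
Why: Palladium-catalysed syn-distannation of the alkyne gives the cis bis-stannane.

Step 11
Reactants: 15 (Z)-iodoalkenol; 18 bis-stannane
Product: 19 (2E,4Z)-3-[(tert-butyldiphenylsilyloxy)methyl]-5-(trimethylstannyl)penta-2,4-dien-1-ol
Conditions: 18 (3 equiv), Pd2(dba)3, AsPh3, CuI, DMF, 40 °C
Reagents that add atoms: none
Why: Stille coupling with retention at both alkenes joins C4 to C5 so that C7 and C4 stay cis across C5=C6 and C3=C4 stays Z; excess bis-stannane should limit double coupling.

Step 12
Reactants: 19 dienylstannane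
Product: 20 (2E,4Z)-3-[(tert-butyldiphenylsilyloxy)methyl]-5-iodopenta-2,4-dien-1-ol
Conditions: I2, CH2Cl2, 0 °C
Reagents that add atoms: iodine, II
Why: Iododestannylation with retention of geometry gives the (Z)-alkenyl iodide at C3.

Step 13
Reactants: 20 iododienol
Product: 21 (2E,4Z)-3-[(tert-butyldiphenylsilyloxy)methyl]-5-iodopenta-2,4-dienal
Conditions: MnO2, CH2Cl2, rt
Reagents that add atoms: none
Why: Chemoselective oxidation of the allylic alcohol to the dienal without E/Z isomerisation.

Step 14
Reactants: 11 diazoketone; 21 iododienal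
Product: 22 diazo aldol adduct (C7 secondary alcohol with the later lactone configuration, C8 diazo, C9 ketone, (3Z,5E)-3-iododiene, 16-OTBDPS; cyclohexane part as in 11)
Conditions: Bu2Mg (20 mol%), ProPhenol ligand (10 mol%, enantiomer chosen for the C7 configuration shown), cis-cyclopentane-1,2-diol (5 mol%), THF, −20 °C
Reagents that add atoms: none
Why: Catalytic asymmetric aldol-type addition of an α-diazo carbonyl compound to an aldehyde (dinuclear magnesium–ProPhenol catalysis) forms C7–C8, the catalyst selecting the face of the dienal and so setting C7, because the stereocentres of 11 are too remote to interfere and the hindered C12 ketone is a poorer electrophile than the aldehyde.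

Step 15
Reactants: 22 diazo aldol adduct
Product: 23 C7 acrylate of 22
Conditions: acryloyl chloride, i-Pr2NEt, CH2Cl2, −40 °C
Reagents that add atoms: acryloyl chloride, C=CC(=O)Cl
Why: O-Acylation of the secondary alcohol installs C17–C19 as an acrylate tethered through the future lactone oxygen; the diazoketone is inert to the acyl chloride under basic conditions.

Step 16
Reactants: 23 diazo acrylate
Product: 24 C8,C9-diketone acrylate (C7 acryloyloxy; C12 ketone retained)
Conditions: dimethyldioxirane (1.05 equiv), acetone/CH2Cl2, −78 °C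
Reagents that add atoms: dimethyldioxirane, CC1(C)OO1
Why: Oxygen-atom transfer to the nucleophilic diazo carbon with loss of N2 gives the C8 ketone, the diazo group reacting far faster than the electron-poor acrylate and the deactivated iododiene at −78 °C.

Step 17
Reactants: 24 diketone acrylate
Product: 25 hydroxy lactone (γ-lactone O–C7/C8/C17/C19 with 8-OH cis to C6 and to the C17 methyl; C9 and C12 ketones)
Conditions: [(Ph3P)CuH]6 (0.25 equiv), toluene, −40 → 0 °C; aq. NH4Cl
Reagents that add atoms: none
Why: Copper hydride reductive aldol cyclisation: conjugate reduction of the acrylate gives a copper (Z)-enolate that adds 5-exo to the adjacent, more electrophilic C8 ketone (C9 is neopentyl and would give a six-membered ring), the tether through O7 placing the C9 acyl branch trans to the C7 dienyl group (8-OH cis to C6) and the chelated chair transition state placing the C17 methyl cis to the hydroxyl, which is also the stable arrangement at epimerisable C17.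

Step 18
Reactants: 25 diketo lactone
Product: 26 9,12-diol (9-OH and 12α-OH; 8-OH free)
Conditions: NaBH4, MeOH/THF (1:4), −40 °C
Reagents that add atoms: none
Why: Hydride reduction of both ketones under local control: at C12 the axial C14–O bond blocks the α-face, so hydride should enter from the β-face (also anti to the epoxide C–O) to give the axial 12α-alcohol, and at C9 Felkin–Anh attack anti to the quaternary C1 branch of C10 should give the C9 configuration of the target.

Step 19
Reactants: 26 diol
Product: 27 9,12-diacetate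
Conditions: Ac2O, pyridine, DMAP (cat.), CH2Cl2, 0 °C → rt
Reagents that add atoms: acetic anhydride, CC(=O)OC(C)=O
Why: Acetylation of the two secondary alcohols; the tertiary, hindered C8 hydroxyl should not be acylated under these conditions.

Step 20
Reactants: 27 acetal diacetate
Product: 28 seco-diol (C2 primary alcohol and 14α-OH free)
Conditions: PPTS, MeOH, 35 °C
Reagents that add atoms: none
Why: Mild acid-catalysed transacetalisation removes the electron-rich anisylidene acetal, while the TBDPS ether, the acetates and the epoxide flanked by the electron-withdrawing C12 acetate should survive.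

Step 21
Reactants: 28 seco-diol
Product: 29 seco-aldehyde (C2 aldehyde on quaternary C1; 14-OH and 8-OH free)
Conditions: TEMPO (cat.), PhI(OAc)2, CH2Cl2, rt
Reagents that add atoms: none
Why: Oxoammonium oxidation is selective for the primary C2 alcohol over the secondary C14 and tertiary C8 alcohols and gives a non-enolisable neopentyl aldehyde.

Step 22
Reactants: 29 seco-aldehyde
Product: 30 macrocyclic 2,14-diol (ten-membered ring closed; 2-OH as in the target; 9,12-diacetate; 16-OTBDPS)
Conditions: CrCl2 (8 equiv), NiCl2 (2 mol%), DMSO/THF (3:1), 2 mM, rt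
Reagents that add atoms: none
Why: Ni(0) formed in situ inserts into the C3–I bond and transmetalation gives a configurationally stable (Z)-alkenylchromium(III) that adds to the C2 aldehyde; this is the Nozaki–Hiyama–Kishi reaction, whose intramolecular form is established for nine- and ten-membered carbocycles. The ten-membered ring is closed by 1,2-addition across C2–C3 (exo with respect to the C=O), all other rings being present. The new stereocentre C2 is set under substrate control: the trans-diequatorial C2/C9 tether should let C3 reach C2 only between C10 and the axial C15 methyl, and the aldehyde face attacked is the one that keeps the bulky O–Cr(III) pseudo-equatorial (anti to C1–C10) with H2 inside, syn to H10. The step needs cyclisation to beat oligomerisation (2 mM; the cis,cis-diene and the trans-substituted lactone pre-fold C3 towards C2), retention of the 3Z geometry, and chemoselectivity for the aldehyde over lactone, acetates, epoxide and the free C8/C14 hydroxyls, which organochromium(III) reagents should provide.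

Step 23
Reactants: 30 macrocyclic diol
Product: 31 2,9,12,14-tetraacetate (16-OTBDPS, 8-OH free)
Conditions: Ac2O, pyridine, DMAP (cat.), CH2Cl2, rt
Reagents that add atoms: acetic anhydride, CC(=O)OC(C)=O
Why: Acetylation of the allylic C2 and axial C14 hydroxyls completes the four acetates; the tertiary C8 hydroxyl should stay free.

Step 24
Reactants: 31 silyl ether
Product: 32 C16 primary allylic alcohol
Conditions: HF·pyridine, pyridine/THF, 0 °C → rt
Reagents that add atoms: none
Why: Fluoride-mediated desilylation, buffered with pyridine so that epoxide, acetates and lactone are kept.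

Step 25
Reactants: 32 allylic alcohol
Product: 33 CNP0128637.1 (2,9,12,14-tetraacetoxy-16-chloro-11,20-epoxy-8-hydroxybriara-3Z,5E-dien-18,7-olide)
Conditions: NCS, PPh3, CH2Cl2, −20 → 0 °C
Reagents that add atoms: N-chlorosuccinimide, O=C1CCC(=O)N1Cl
Why: Appel-type chlorination: the primary allylic oxyphosphonium is displaced by chloride in SN2 fashion (no transposition to C6), the tertiary C8 hydroxyl being too hindered to be activated.

Compound list

1 | (E)-3-(tert-butyldimethylsilyloxy)-N,N-dimethylbuta-1,3-dien-1-amine | CN(C)/C=C/C(=C)O[Si](C)(C)C(C)(C)C | starting material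
2 | ethyl (E)-3-methyl-4-oxobut-2-enoate | CCOC(=O)/C=C(\C)C=O | starting material
3 | cycloadduct: ethyl 3-(tert-butyldimethylsilyloxy)-5-(dimethylamino)-6-formyl-6-methylcyclohex-3-ene-1-carboxylate (amine cis, ester trans to formyl) | CCOC(=O)[C@H]1CC(O[Si](C)(C)C(C)(C)C)=C[C@H](N(C)C)[C@]1(C)C=O | intermediate
4 | ethyl (1S,2S)-2-formyl-2-methyl-5-oxocyclohex-3-ene-1-carboxylate | CCOC(=O)[C@H]1CC(=O)C=C[C@]1(C)C=O | intermediate
5 | ethyl 2-formyl-2-methyl-6-methylidene-5-oxocyclohex-3-ene-1-carboxylate (centres as in 4) | CCOC(=O)[C@H]1C(=C)C(=O)C=C[C@]1(C)C=O | intermediate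
6 | ethyl 5-formyl-5-methyl-8-oxo-1-oxaspiro[2.5]oct-6-ene-4-carboxylate (epoxide O α, trans to ester) | CCOC(=O)[C@H]1[C@@]2(CO2)C(=O)C=C[C@]1(C)C=O | intermediate
7 | ethyl 5-(hydroxymethyl)-5-methyl-8-oxo-1-oxaspiro[2.5]oct-6-ene-4-carboxylate | CCOC(=O)[C@H]1[C@@]2(CO2)C(=O)C=C[C@]1(C)CO | intermediate
8 | 5-(hydroxymethyl)-5-methyl-8-oxo-1-oxaspiro[2.5]oct-6-ene-4-carboxylic acid | OC(=O)[C@H]1[C@@]2(CO2)C(=O)C=C[C@]1(C)CO | intermediate
9 | anisylidene acetal acid (C2–O/14α-O 1,3-dioxane, aryl equatorial; 12-ketone; 11,20-epoxide; C9 acid) | OC(=O)[C@H]1[C@@]2(CO2)C(=O)C[C@@H]3O[C@H](c4ccc(OC)cc4)OC[C@]13C | intermediate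
10 | mixed isobutyl carbonic anhydride of 9 | CC(C)COC(=O)OC(=O)[C@H]1[C@@]2(CO2)C(=O)C[C@@H]3O[C@H](c4ccc(OC)cc4)OC[C@]13C | intermediate
11 | diazomethyl ketone (C9 ketone, C8 diazo carbon; rest as 9) | [N-]=[N+]=CC(=O)[C@H]1[C@@]2(CO2)C(=O)C[C@@H]3O[C@H](c4ccc(OC)cc4)OC[C@]13C | intermediate
12 | but-2-yne-1,4-diol | OCC#CCO | starting material
13 | 4-(tert-butyldiphenylsilyloxy)but-2-yn-1-ol | OCC#CCO[Si](c1ccccc1)(c1ccccc1)C(C)(C)C | intermediate
14 | sodium alkenylaluminate (five-membered oxaluminacycle, Al on C5) | [Na+].COCCO[Al-]1(OCCOC)OCC=C1CO[Si](c1ccccc1)(c1ccccc1)C(C)(C)C | intermediate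
15 | (Z)-4-(tert-butyldiphenylsilyloxy)-3-iodobut-2-en-1-ol | OC/C=C(\I)CO[Si](c1ccccc1)(c1ccccc1)C(C)(C)C | intermediate
16 | acetylene | C#C | starting material
17 | hexamethylditin | C[Sn](C)(C)[Sn](C)(C)C | starting material
18 | (Z)-1,2-bis(trimethylstannyl)ethene | C[Sn](C)(C)/C=C\[Sn](C)(C)C | intermediate
19 | (2E,4Z)-3-[(tert-butyldiphenylsilyloxy)methyl]-5-(trimethylstannyl)penta-2,4-dien-1-ol | OC/C=C(\C=C/[Sn](C)(C)C)CO[Si](c1ccccc1)(c1ccccc1)C(C)(C)C | intermediate
20 | (2E,4Z)-3-[(tert-butyldiphenylsilyloxy)methyl]-5-iodopenta-2,4-dien-1-ol | OC/C=C(\C=C/I)CO[Si](c1ccccc1)(c1ccccc1)C(C)(C)C | intermediate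
21 | (2E,4Z)-3-[(tert-butyldiphenylsilyloxy)methyl]-5-iodopenta-2,4-dienal | O=C/C=C(\C=C/I)CO[Si](c1ccccc1)(c1ccccc1)C(C)(C)C | intermediate
22 | diazo aldol adduct (7-OH, C8 diazo, C9 ketone, 3Z,5E-3-iododiene, 16-OTBDPS; cyclohexane part as 11) | I/C=C\C(CO[Si](c1ccccc1)(c1ccccc1)C(C)(C)C)=C/[C@H](O)C(=[N+]=[N-])C(=O)[C@H]1[C@@]2(CO2)C(=O)C[C@@H]3O[C@H](c4ccc(OC)cc4)OC[C@]13C | intermediate
23 | C7 acrylate of 22 | I/C=C\C(CO[Si](c1ccccc1)(c1ccccc1)C(C)(C)C)=C/[C@H](OC(=O)C=C)C(=[N+]=[N-])C(=O)[C@H]1[C@@]2(CO2)C(=O)C[C@@H]3O[C@H](c4ccc(OC)cc4)OC[C@]13C | intermediate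
24 | C8,C9-diketone with C7 acryloyloxy group | I/C=C\C(CO[Si](c1ccccc1)(c1ccccc1)C(C)(C)C)=C/[C@H](OC(=O)C=C)C(=O)C(=O)[C@H]1[C@@]2(CO2)C(=O)C[C@@H]3O[C@H](c4ccc(OC)cc4)OC[C@]13C | intermediate
25 | hydroxy lactone with C9 and C12 ketones (8-OH cis to C6 and to C17-Me) | I/C=C\C(CO[Si](c1ccccc1)(c1ccccc1)C(C)(C)C)=C/[C@@H]1OC(=O)[C@H](C)[C@@]1(O)C(=O)[C@H]1[C@@]2(CO2)C(=O)C[C@@H]3O[C@H](c4ccc(OC)cc4)OC[C@]13C | intermediate
26 | 9,12-diol lactone (12α-OH) | I/C=C\C(CO[Si](c1ccccc1)(c1ccccc1)C(C)(C)C)=C/[C@@H]1OC(=O)[C@H](C)[C@@]1(O)[C@@H](O)[C@H]1[C@@]2(CO2)[C@H](O)C[C@@H]3O[C@H](c4ccc(OC)cc4)OC[C@]13C | intermediate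
27 | 9,12-diacetate, anisylidene acetal | I/C=C\C(CO[Si](c1ccccc1)(c1ccccc1)C(C)(C)C)=C/[C@@H]1OC(=O)[C@H](C)[C@@]1(O)[C@@H](OC(C)=O)[C@H]1[C@@]2(CO2)[C@H](OC(C)=O)C[C@@H]3O[C@H](c4ccc(OC)cc4)OC[C@]13C | intermediate
28 | seco-diol (C2 CH2OH, 14α-OH) | I/C=C\C(CO[Si](c1ccccc1)(c1ccccc1)C(C)(C)C)=C/[C@@H]1OC(=O)[C@H](C)[C@@]1(O)[C@@H](OC(C)=O)[C@H]1[C@@]2(CO2)[C@H](OC(C)=O)C[C@H](O)[C@]1(C)CO | intermediate
29 | seco-aldehyde (C2 CHO on C1; C3 (Z)-iodide) | I/C=C\C(CO[Si](c1ccccc1)(c1ccccc1)C(C)(C)C)=C/[C@@H]1OC(=O)[C@H](C)[C@@]1(O)[C@@H](OC(C)=O)[C@H]1[C@@]2(CO2)[C@H](OC(C)=O)C[C@H](O)[C@]1(C)C=O | intermediate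
30 | macrocyclic 2,14-diol (ten-membered ring closed) | O[C@H]1/C=C\C(CO[Si](c2ccccc2)(c2ccccc2)C(C)(C)C)=C/[C@@H]2OC(=O)[C@H](C)[C@@]2(O)[C@@H](OC(C)=O)[C@H]2[C@@]3(CO3)[C@H](OC(C)=O)C[C@H](O)[C@]12C | intermediate
31 | 2,9,12,14-tetraacetate, 16-OTBDPS | CC(=O)O[C@H]1/C=C\C(CO[Si](c2ccccc2)(c2ccccc2)C(C)(C)C)=C/[C@@H]2OC(=O)[C@H](C)[C@@]2(O)[C@@H](OC(C)=O)[C@H]2[C@@]3(CO3)[C@H](OC(C)=O)C[C@H](OC(C)=O)[C@]12C | intermediate
32 | 16-hydroxy tetraacetate | CC(=O)O[C@H]1/C=C\C(CO)=C/[C@@H]2OC(=O)[C@H](C)[C@@]2(O)[C@@H](OC(C)=O)[C@H]2[C@@]3(CO3)[C@H](OC(C)=O)C[C@H](OC(C)=O)[C@]12C | intermediate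
33 | CNP0128637.1 | CC(=O)O[C@H]1/C=C\C(CCl)=C/[C@@H]2OC(=O)[C@H](C)[C@@]2(O)[C@@H](OC(C)=O)[C@H]2[C@@]3(CO3)[C@H](OC(C)=O)C[C@H](OC(C)=O)[C@]12C | target

Total step count: 25. Longest linear sequence: 19 steps (steps 1–7 and 14–25).

Steps most likely to fail

Step 22: the aldehyde may be attacked on its other face (poor facial selectivity at C2), and intermolecular coupling may compete with ring closure. The fallback sets out from 29 and comes back at 30: the cyclisation is run as before, the resulting C2-epimeric macrocyclic carbinol mixture F1 is oxidised at the allylic position only (MnO2, CH2Cl2; the C14 and C8 hydroxyls stay) to the macrocyclic dienone F2, and Luche reduction (NaBH4, CeCl3, MeOH, −78 °C) should deliver hydride from the exposed periphery of the ring, so that C2 is set by ketone reduction instead of by the C–C bond formation.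

Step 17: copper hydride may reduce the vicinal diketone (1,2-reduction), or the copper enolate may epimerise the doubly activated C7–H before the ring closes. The fallback sets out from 24 and comes back at 25: an amine-catalysed intramolecular Morita–Baylis–Hillman reaction (DABCO, THF, 0 °C), with no hydride present while the 1,2-diketone exists, should give the α-methylene-β-hydroxy lactone F3. Conjugate reduction of its exo-methylene group ([(Ph3P)CuH]6, toluene, 0 °C) and equilibration at C17 (DBU) then return 25.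

Step 14: the catalyst may not control the face of the dienal with this bulky diazoketone donor (low selectivity at C7). The fallback sets out from 11 and 21 and comes back at 22: an uncatalysed, DBU-mediated aldol addition gives the C7-epimeric diazo aldol mixture F4, and MnO2 oxidises the dienylic carbinol to the 2-diazo-1,3-dione F5. Reagent-controlled reduction with BINAL-H (THF, −100 °C) should then reduce the conjugated C7 ketone and leave the saturated, hindered C12 ketone and the C9 carbonyl.

Further compounds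

F1 | step 22 | C2-epimeric mixture of macrocyclic 2,14-diol | OC1/C=C\C(CO[Si](c2ccccc2)(c2ccccc2)C(C)(C)C)=C/[C@@H]2OC(=O)[C@H](C)[C@@]2(O)[C@@H](OC(C)=O)[C@H]2[C@@]3(CO3)[C@H](OC(C)=O)C[C@H](O)[C@]12C
F2 | step 22 | macrocyclic C2 ketone (3Z,5E-dienone) | O=C1/C=C\C(CO[Si](c2ccccc2)(c2ccccc2)C(C)(C)C)=C/[C@@H]2OC(=O)[C@H](C)[C@@]2(O)[C@@H](OC(C)=O)[C@H]2[C@@]3(CO3)[C@H](OC(C)=O)C[C@H](O)[C@]12C
F3 | step 17 | α-methylene-β-hydroxy lactone (C17=CH2, 8-OH) | I/C=C\C(CO[Si](c1ccccc1)(c1ccccc1)C(C)(C)C)=C/[C@@H]1OC(=O)C(=C)[C@@]1(O)C(=O)[C@H]1[C@@]2(CO2)C(=O)C[C@@H]3O[C@H](c4ccc(OC)cc4)OC[C@]13C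
F4 | step 14 | diazo aldol adduct as C7-epimer mixture | I/C=C\C(CO[Si](c1ccccc1)(c1ccccc1)C(C)(C)C)=C/C(O)C(=[N+]=[N-])C(=O)[C@H]1[C@@]2(CO2)C(=O)C[C@@H]3O[C@H](c4ccc(OC)cc4)OC[C@]13C
F5 | step 14 | 2-diazo-1,3-dione (C7 and C9 ketones) | I/C=C\C(CO[Si](c1ccccc1)(c1ccccc1)C(C)(C)C)=C/C(=O)C(=[N+]=[N-])C(=O)[C@H]1[C@@]2(CO2)C(=O)C[C@@H]3O[C@H](c4ccc(OC)cc4)OC[C@]13C
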